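**Retrosynthetic overview**

1. Numbering: ring carbon C1 bears the benzoyloxymethyl carbon C7, C2 is the vinylic CH, C3 carries the benzoate, C4–C6 carry the three hydroxyls. The last disconnection is the target from its 4,5-O-isopropylidene derivative; the cis-4,5-diol travels as a temporary dioxolane ring.
2. Key disconnection: ring bond C1–C6, opened to an acyclic (Z)-alkenyl iodide (C1–I) and an aldehyde (C6). Forward, an intramolecular Nozaki–Hiyama–Kishi coupling joins these two electrophilic carbons by polarity reversal at C1, closes the cyclohexene and creates the C6 carbinol with both benzoates already in place.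
3. Enabling feature: C6 is a secondary allylic carbinol bonded directly to the vinylic carbon C1 of the endocyclic C1=C2 bond (the retron of an alkenylmetal–aldehyde addition, Z geometry enforced by the ring). The adjacent cis-diol at C4/C5 can be locked in a dioxolane that holds both reacting arms on one face.
4. Chiral pool: D-arabinose supplies C2–C6 (its C1–C5) and the C3, C4, C5 stereocentres (its C2, C3, C4) unchanged. Its aldehyde carbon becomes the vinylic CH and its CH2OH the new carbinol; C1 and C7 come from an α-iodo ester ylide.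
5. Ring order: dioxolane first (step 1), cyclohexene second (step 8), dioxolane opened last (step 9).

Key step: step 8

**Route**

Step 1
Reactants: 1 D-arabinose; 2 2,2-dimethoxypropane
Product: 3 3,4-O-isopropylidene-D-arabinopyranose
Conditions: Me2C(OMe)2 (1.5 equiv), TsOH·H2O (cat.), DMF, rt; Et3N quench
Reagents that add atoms: 2,2-dimethoxypropane 2, COC(C)(C)OC
Why: Kinetic acid-catalysed ketal exchange (acetonide formation) with a limited amount of reagent should ketalise the cis-3,4-diol of the pyranose first, leaving the anomeric and C2 hydroxyls free and changing no stereocentre.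

Step 2
Reactants: 3 3,4-O-isopropylidene-D-arabinopyranose; 4 ethyl (triphenylphosphoranylidene)acetate; 5 N-iodosuccinimide
Product: 7 ethyl (Z)-2,3-dideoxy-2-iodo-5,6-O-isopropylidene-D-arabino-hept-2-enonate, via iodo ylide 6 (not isolated)
Conditions: 4 (2.0 equiv), NIS (2.0 equiv), CH2Cl2, −20 °C; then 3, PhCO2H (cat.), 40 °C
Reagents that add atoms: ethyl (triphenylphosphoranylidene)acetate 4, CCOC(=O)C=P(c1ccccc1)(c1ccccc1)c1ccccc1; N-iodosuccinimide 5, O=C1CCC(=O)N1I
Why: Wittig olefination of the open hydroxy-aldehyde form of the lactol by the stabilised iodo ylide 6 (formed from 4 by iodination with NIS, the succinimide anion taking the proton) should place the ester trans to the sugar chain and hence iodine cis to it (Z), the geometry the later ring closure needs, without touching a stereocentre.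

Step 3
Reactants: 7 ethyl (Z)-2,3-dideoxy-2-iodo-5,6-O-isopropylidene-D-arabino-hept-2-enonate; 8 tert-butyldimethylsilyl chloride
Product: 9 ethyl (Z)-7-O-(tert-butyldimethylsilyl)-2,3-dideoxy-2-iodo-5,6-O-isopropylidene-D-arabino-hept-2-enonate
Conditions: TBSCl (1.1 equiv), imidazole, CH2Cl2, 0 °C
Reagents that add atoms: tert-butyldimethylsilyl chloride 8, CC(C)(C)[Si](C)(C)Cl
Why: Imidazole-mediated silylation is selective for the unhindered primary hydroxyl over the secondary allylic one flanked by the dioxolane and the iodoalkene.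

Step 4
Reactants: 9 ethyl (Z)-7-O-(tert-butyldimethylsilyl)-2,3-dideoxy-2-iodo-5,6-O-isopropylidene-D-arabino-hept-2-enonate
Product: 10 (Z)-7-O-(tert-butyldimethylsilyl)-2,3-dideoxy-2-iodo-5,6-O-isopropylidene-D-arabino-hept-2-enitol
Conditions: i-Bu2AlH (4 equiv), CH2Cl2, −78 °C; aq. potassium sodium tartrate
Reagents that add atoms: none
Why: i-Bu2AlH reduces the conjugated ester in a 1,2 sense to the 2-iodoallylic alcohol at low temperature, where the alkenyl iodide, silyl ether and ketal are inert and the alkene geometry is kept; it is done before any benzoate is present.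

Step 5
Reactants: 10 (Z)-7-O-(tert-butyldimethylsilyl)-2,3-dideoxy-2-iodo-5,6-O-isopropylidene-D-arabino-hept-2-enitol; 11 benzoyl chloride
Product: 12 (Z)-1,4-di-O-benzoyl-7-O-(tert-butyldimethylsilyl)-2,3-dideoxy-2-iodo-5,6-O-isopropylidene-D-arabino-hept-2-enitol
Conditions: BzCl (2.5 equiv), pyridine, DMAP (cat.), CH2Cl2, 0 °C to rt
Reagents that add atoms: benzoyl chloride 11, O=C(Cl)c1ccccc1
Why: DMAP-catalysed acylation esterifies both free hydroxyls, which are exactly the two oxygens (on C7 and C3 of the target) that carry benzoates, without touching a stereocentre.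

Step 6
Reactants: 12 (Z)-1,4-di-O-benzoyl-7-O-(tert-butyldimethylsilyl)-2,3-dideoxy-2-iodo-5,6-O-isopropylidene-D-arabino-hept-2-enitol
Product: 13 (Z)-1,4-di-O-benzoyl-2,3-dideoxy-2-iodo-5,6-O-isopropylidene-D-arabino-hept-2-enitol
Conditions: HF·pyridine, pyridine, THF, 0 °C to rt
Reagents that add atoms: none
Why: Fluoride cleaves the primary silyl ether under buffered, non-basic conditions that should avoid benzoate migration or hydrolysis and leave the acetonide intact.

Step 7
Reactants: 13 (Z)-1,4-di-O-benzoyl-2,3-dideoxy-2-iodo-5,6-O-isopropylidene-D-arabino-hept-2-enitol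
Product: 14 (Z)-4,7-di-O-benzoyl-5,6-dideoxy-6-iodo-2,3-O-isopropylidene-aldehydo-D-lyxo-hept-5-enose
Conditions: Dess–Martin periodinane, CH2Cl2, 0 °C to rt; used crude
Reagents that add atoms: none
Why: Dess–Martin oxidation converts the primary alcohol to the aldehyde under neutral conditions, so the epimerisable centre α to the carbonyl on the cis-dioxolane should keep its configuration; the aldehyde is used at once.

Step 8
Reactants: 14 (Z)-4,7-di-O-benzoyl-5,6-dideoxy-6-iodo-2,3-O-isopropylidene-aldehydo-D-lyxo-hept-5-enose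
Product: 16 [(3R,4S,5R,6S)-3-(benzoyloxy)-6-hydroxy-4,5-(isopropylidenedioxy)cyclohex-1-en-1-yl]methyl benzoate, via alkenylchromium dichloride 15 (not isolated)
Conditions: CrCl2 (5 equiv), NiCl2 (2 mol %), degassed DMF, rt, 0.005 M; aqueous work-up
Reagents that add atoms: none
Why: CrCl2 reduces NiCl2 to zerovalent nickel, which inserts into the C1–I bond with retention of the Z geometry; transmetalation to trivalent chromium gives alkenylchromium dichloride 15, whose chromium binds the C6 aldehyde and delivers C1 to it, so two carbons that are both electrophilic in 14 are joined by polarity reversal of C1. The closest known reaction type is the intramolecular Nozaki–Hiyama–Kishi cyclisation of sugar-derived haloalkenyl aldehydes to carbocyclic allylic alcohols. The cyclohexene closes in a 6-exo-trig mode at the aldehyde, the alkene becoming endocyclic because the metal is cis to the chain, and the cis-fused dioxolane pre-organises both arms on one face. The new C6 stereocentre is set under substrate control: in the half-chair transition state with the C3 benzoate pseudo-equatorial, the chromium-bound C6–O bond should develop pseudo-axially, away from the CH2OBz group on C1 (allylic 1,2-strain) and anti to the C5–O bond (dipole minimisation), giving the 5,6-trans (6S) alcohol. The step needs addition to the aldehyde in the presence of two benzoates, one of them β to the metal, and no epimerisation at C5; the weakly basic and weakly nucleophilic alkenylchromium, the neutral medium, high dilution and fast intramolecular capture are expected to secure this.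

Step 9
Reactants: 16 [(3R,4S,5R,6S)-3-(benzoyloxy)-6-hydroxy-4,5-(isopropylidenedioxy)cyclohex-1-en-1-yl]methyl benzoate
Product: 17 [(3R,4R,5R,6S)-3-(benzoyloxy)-4,5,6-trihydroxycyclohex-1-en-1-yl]methyl benzoate (CNP0178138.1)
Conditions: CF3CO2H/H2O (9:1), CH2Cl2, 0 °C
Reagents that add atoms: none
Why: Acid-catalysed hydrolysis of the isopropylidene ketal frees the cis-4,5-diol, while benzoates are stable to acid and no C–O bond at a stereocentre is broken.

**Compound list**

1 | D-arabinose (drawn as the open-chain aldehyde; it reacts as the pyranose) | O=C[C@@H](O)[C@H](O)[C@H](O)CO | starting material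
2 | 2,2-dimethoxypropane | COC(C)(C)OC | starting material
3 | 3,4-O-isopropylidene-D-arabinopyranose (lactol; anomers interconvert, β-anomer drawn) | O[C@H]1[C@@H](O)[C@@H]2OC(C)(C)O[C@@H]2CO1 | intermediate
4 | ethyl (triphenylphosphoranylidene)acetate | CCOC(=O)C=P(c1ccccc1)(c1ccccc1)c1ccccc1 | starting material
5 | N-iodosuccinimide | O=C1CCC(=O)N1I | starting material
6 | ethyl iodo(triphenylphosphoranylidene)acetate (iodo ylide) | CCOC(=O)C(I)=P(c1ccccc1)(c1ccccc1)c1ccccc1 | intermediate
7 | ethyl (Z)-2,3-dideoxy-2-iodo-5,6-O-isopropylidene-D-arabino-hept-2-enonate | CCOC(=O)/C(I)=C/[C@@H](O)[C@@H]1OC(C)(C)O[C@@H]1CO | intermediate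
8 | tert-butyldimethylsilyl chloride | CC(C)(C)[Si](C)(C)Cl | starting material
9 | ethyl (Z)-7-O-(tert-butyldimethylsilyl)-2,3-dideoxy-2-iodo-5,6-O-isopropylidene-D-arabino-hept-2-enonate | CCOC(=O)/C(I)=C/[C@@H](O)[C@@H]1OC(C)(C)O[C@@H]1CO[Si](C)(C)C(C)(C)C | intermediate
10 | (Z)-7-O-(tert-butyldimethylsilyl)-2,3-dideoxy-2-iodo-5,6-O-isopropylidene-D-arabino-hept-2-enitol | OC/C(I)=C/[C@@H](O)[C@@H]1OC(C)(C)O[C@@H]1CO[Si](C)(C)C(C)(C)C | intermediate
11 | benzoyl chloride | O=C(Cl)c1ccccc1 | starting material
12 | (Z)-1,4-di-O-benzoyl-7-O-(tert-butyldimethylsilyl)-2,3-dideoxy-2-iodo-5,6-O-isopropylidene-D-arabino-hept-2-enitol | O=C(OC/C(I)=C/[C@@H](OC(=O)c1ccccc1)[C@@H]2OC(C)(C)O[C@@H]2CO[Si](C)(C)C(C)(C)C)c1ccccc1 | intermediate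
13 | (Z)-1,4-di-O-benzoyl-2,3-dideoxy-2-iodo-5,6-O-isopropylidene-D-arabino-hept-2-enitol | O=C(OC/C(I)=C/[C@@H](OC(=O)c1ccccc1)[C@@H]2OC(C)(C)O[C@@H]2CO)c1ccccc1 | intermediate
14 | (Z)-4,7-di-O-benzoyl-5,6-dideoxy-6-iodo-2,3-O-isopropylidene-aldehydo-D-lyxo-hept-5-enose (the aldehyde of 13) | O=C(OC/C(I)=C/[C@@H](OC(=O)c1ccccc1)[C@@H]2OC(C)(C)O[C@@H]2C=O)c1ccccc1 | intermediate
15 | alkenylchromium dichloride of 14 (trivalent chromium in place of iodine, solvent ligands omitted) | O=C(OC/C(=C/[C@@H](OC(=O)c1ccccc1)[C@@H]2OC(C)(C)O[C@@H]2C=O)[Cr](Cl)Cl)c1ccccc1 | intermediate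
16 | [(3R,4S,5R,6S)-3-(benzoyloxy)-6-hydroxy-4,5-(isopropylidenedioxy)cyclohex-1-en-1-yl]methyl benzoate (4,5-O-isopropylidene derivative of 17) | O=C(OCC1=C[C@@H](OC(=O)c2ccccc2)[C@@H]3OC(C)(C)O[C@@H]3[C@H]1O)c1ccccc1 | intermediate
17 | [(3R,4R,5R,6S)-3-(benzoyloxy)-4,5,6-trihydroxycyclohex-1-en-1-yl]methyl benzoate | O=C(OCC1=C[C@@H](OC(=O)c2ccccc2)[C@H](O)[C@H](O)[C@H]1O)c1ccccc1 | target

**Step count and risks**

Total steps: 9. Longest linear sequence: 9 steps (1 to 17).

Steps most likely to fail:

Step 8. The process at risk is poor facial selectivity in the addition of the alkenylchromium to the aldehyde, so that the carbinol oxygen ends up cis to the C5 oxygen. The fallback sets out from 14 and corrects C6 after the ring is closed instead of during closure. The same CrCl2/NiCl2 closure is accepted as it comes and gives the C6 epimer of 16, [(3R,4S,5R,6R)-3-(benzoyloxy)-6-hydroxy-4,5-(isopropylidenedioxy)cyclohex-1-en-1-yl]methyl benzoate F1. Mitsunobu inversion (ClCH2CO2H, PPh3, DIAD, toluene, 0 °C), with the nucleophile entering from the convex face opposite the dioxolane, should give the 5,6-trans 6-O-chloroacetyl derivative of 16 F2. Thiourea and NaHCO3 in EtOH at 50 °C then remove the chloroacetyl group in the presence of the benzoates, and the route is rejoined at 16.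

Step 2. The process at risk is slow olefination: the weakly nucleophilic iodo ylide may decay, or the product may close by oxa-Michael addition, before the small equilibrium share of open-chain aldehyde is consumed. The fallback sets out from 3 and builds the iodoalkene by directed trans-hydroalumination and iodination of an alkyne:
- Ohira–Bestmann homologation (dimethyl (1-diazo-2-oxopropyl)phosphonate, K2CO3, MeOH, rt) should give 1,2-dideoxy-4,5-O-isopropylidene-D-arabino-hex-1-ynitol F3.
- TBSCl and imidazole silylate the primary hydroxyl to 6-O-(tert-butyldimethylsilyl)-1,2-dideoxy-4,5-O-isopropylidene-D-arabino-hex-1-ynitol F4.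
- The dianion (n-BuLi, 2.2 equiv, THF, −78 °C) adds to paraformaldehyde to give 7-O-(tert-butyldimethylsilyl)-2,3-dideoxy-5,6-O-isopropylidene-D-arabino-hept-2-ynitol F5.
- TESCl (1 equiv, 2,6-lutidine, CH2Cl2, −78 °C) caps the primary propargylic hydroxyl to give 7-O-(tert-butyldimethylsilyl)-2,3-dideoxy-5,6-O-isopropylidene-1-O-triethylsilyl-D-arabino-hept-2-ynitol F6.
- NaAlH2(OCH2CH2OCH3)2 in THF at 0 °C, directed by the free secondary propargylic hydroxyl, delivers hydride to the proximal and aluminium to the distal alkyne carbon in a trans sense. Iodine at −78 °C should then give (Z)-7-O-(tert-butyldimethylsilyl)-2,3-dideoxy-2-iodo-5,6-O-isopropylidene-1-O-triethylsilyl-D-arabino-hept-2-enitol F7.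
- PPTS in MeOH at 0 °C removes only the triethylsilyl group, and the route is rejoined at 10.

Step 9. The process at risk is acid-promoted ionisation of the doubly allylic cyclohexene (allylic transposition or elimination), or migration of the C3 benzoate to the freed C4 hydroxyl, competing with the slow hydrolysis of a cis-fused dioxolane. The fallback sets out from 13, where the alkene is deactivated by iodine and no allylic alcohol is present, and replaces the ketal by fluoride-labile silyl ethers before ring closure: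
- Aqueous AcOH (80 %, 50 °C) removes the acetonide to give (Z)-1,4-di-O-benzoyl-2,3-dideoxy-2-iodo-D-arabino-hept-2-enitol F8.
- TESOTf and 2,6-lutidine give its 5,6,7-tris-O-triethylsilyl ether F9.
- Swern oxidation ((COCl)2, DMSO, Et3N, −78 to −30 °C), which cleaves and oxidises only the primary triethylsilyl ether, should give (Z)-4,7-di-O-benzoyl-5,6-dideoxy-6-iodo-2,3-bis-O-triethylsilyl-aldehydo-D-lyxo-hept-5-enose F10.
- The CrCl2/NiCl2 closure of step 8 gives [(3R,4S,5R,6S)-3-(benzoyloxy)-6-hydroxy-4,5-bis(triethylsilyloxy)cyclohex-1-en-1-yl]methyl benzoate F11.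
- HF·pyridine in THF/pyridine removes the silyl ethers without ionising conditions and rejoins the route at 17.

**Further compounds**

F1 | step 8 | [(3R,4S,5R,6R)-3-(benzoyloxy)-6-hydroxy-4,5-(isopropylidenedioxy)cyclohex-1-en-1-yl]methyl benzoate (C6 epimer of 16) | O=C(OCC1=C[C@@H](OC(=O)c2ccccc2)[C@@H]3OC(C)(C)O[C@@H]3[C@@H]1O)c1ccccc1
F2 | step 8 | 6-O-chloroacetyl derivative of 16 | O=C(OCC1=C[C@@H](OC(=O)c2ccccc2)[C@@H]3OC(C)(C)O[C@@H]3[C@H]1OC(=O)CCl)c1ccccc1
F3 | step 2 | 1,2-dideoxy-4,5-O-isopropylidene-D-arabino-hex-1-ynitol | C#C[C@@H](O)[C@@H]1OC(C)(C)O[C@@H]1CO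
F4 | step 2 | 6-O-(tert-butyldimethylsilyl)-1,2-dideoxy-4,5-O-isopropylidene-D-arabino-hex-1-ynitol | C#C[C@@H](O)[C@@H]1OC(C)(C)O[C@@H]1CO[Si](C)(C)C(C)(C)C
F5 | step 2 | 7-O-(tert-butyldimethylsilyl)-2,3-dideoxy-5,6-O-isopropylidene-D-arabino-hept-2-ynitol | OCC#C[C@@H](O)[C@@H]1OC(C)(C)O[C@@H]1CO[Si](C)(C)C(C)(C)C
F6 | step 2 | 7-O-(tert-butyldimethylsilyl)-2,3-dideoxy-5,6-O-isopropylidene-1-O-triethylsilyl-D-arabino-hept-2-ynitol | CC[Si](CC)(CC)OCC#C[C@@H](O)[C@@H]1OC(C)(C)O[C@@H]1CO[Si](C)(C)C(C)(C)C
F7 | step 2 | (Z)-7-O-(tert-butyldimethylsilyl)-2,3-dideoxy-2-iodo-5,6-O-isopropylidene-1-O-triethylsilyl-D-arabino-hept-2-enitol | CC[Si](CC)(CC)OC/C(I)=C/[C@@H](O)[C@@H]1OC(C)(C)O[C@@H]1CO[Si](C)(C)C(C)(C)C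
F8 | step 9 | (Z)-1,4-di-O-benzoyl-2,3-dideoxy-2-iodo-D-arabino-hept-2-enitol | O=C(OC/C(I)=C/[C@@H](OC(=O)c1ccccc1)[C@H](O)[C@H](O)CO)c1ccccc1
F9 | step 9 | (Z)-1,4-di-O-benzoyl-2,3-dideoxy-2-iodo-5,6,7-tris-O-triethylsilyl-D-arabino-hept-2-enitol | O=C(OC/C(I)=C/[C@@H](OC(=O)c1ccccc1)[C@H](O[Si](CC)(CC)CC)[C@H](O[Si](CC)(CC)CC)CO[Si](CC)(CC)CC)c1ccccc1
F10 | step 9 | (Z)-4,7-di-O-benzoyl-5,6-dideoxy-6-iodo-2,3-bis-O-triethylsilyl-aldehydo-D-lyxo-hept-5-enose | O=C(OC/C(I)=C/[C@@H](OC(=O)c1ccccc1)[C@H](O[Si](CC)(CC)CC)[C@H](O[Si](CC)(CC)CC)C=O)c1ccccc1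
F11 | step 9 | [(3R,4S,5R,6S)-3-(benzoyloxy)-6-hydroxy-4,5-bis(triethylsilyloxy)cyclohex-1-en-1-yl]methyl benzoate | O=C(OCC1=C[C@@H](OC(=O)c2ccccc2)[C@H](O[Si](CC)(CC)CC)[C@H](O[Si](CC)(CC)CC)[C@H]1O)c1ccccc1
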